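The numbers in the tables are simulated for substances that don't exist; scatter was added.

Temperature is the setting to choose for the next run, and the one warning against heat comes from the elm run, whose target falls with time at 40 °C. North-west, west, south-west and east share one charge and differ in temperature, so the decision is whether that warning holds for them.

| flask | substrate | reagent | temperature | remark | time |
|---|---|---|---|---|---|
| larch | 21 mM | 14.2 mM | 12 °C | run made earlier |  |
| elm | 33 mM | 14.2 mM | 40 °C | run made earlier |  |
| alder | 15 mM | 28 mM | 12 °C | run made earlier |  |
| north-west | 15 mM | 14.2 mM |  | at 50 °C until 2.5 h, from then on at 0 °C | 8.0 h |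
| west | 15 mM | 14.2 mM | 50 °C |  | 8.0 h |
| south-west | 15 mM | 14.2 mM | 0 °C |  | 8.0 h |
| east | 15 mM | 14.2 mM | 25 °C |  | 8.0 h |

- larch (time / h: target / %): 3.00: 48; 5.00: 52; 8.00: 57; 12.0: 57; 20.0: 56; 25.0: 61; 40.0: 57
- elm (time / h: target / %): 1.50: 30; 3.00: 25; 5.00: 25; 6.00: 24; 8.00: 19; 10.0: 15
- alder (time / h: target / %): 3.00: 89; 10.0: 97; 20.0: 101; 30.0: 100; 40.0: 95

(standard deviation of a reading: 2 percentage points)



- the best flask by amount of target, in percent of the substrate charged; "all alike" if 1.5 percentage points covers them all (north-west / west / south-west / east / all alike)
- amount of target at the end, in percent of the substrate charged, north-west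
- amount of target at the end, in percent of the substrate charged, west
- amount of target at the end, in percent of the substrate charged, south-west
- amount of target at the end, in percent of the substrate charged, east

Alder, with reagent in excess, stands at 101 % at 20.0 h and 95 % at 40.0 h, so at 12 °C one substrate gives about one target. Larch also holds at that temperature, with 57 % at 8.00 h and 57 % at 40.0 h. Elm falls from 30 % at 1.50 h to 15 % at 10.0 h.

The useful scale takes equal charges as its zero. The surplus share, (starting [substrate] − starting [reagent]) / starting [substrate], is the part of the substrate charged that stays over once each reagent has taken one substrate: by charge, reagent is then the limiting reagent. For the flasks asked about it is 5.33 %, while elm stands at 57.0 %. By charge, elm therefore has substrate to spare beside its target.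

The reckoning here is that the fall needs substrate as a partner, so a flask near the zero should lose target while substrate lasts and then flatten, instead of following elm down. The charge therefore stays as it is, east is the flask to try first, and west is not written off.

The forecast also names east as best, with 30 % for north-west, 7 % for west, 58 % for south-west and 61 % for east. For west it says “about 53% formed quickly, then decays to about 7%”. The two reckonings part at west.

The flasks give 68.7 % in north-west, 67.9 % in west, 59.2 % in south-west and 74.8 % in east, so east is best.

    substrate + reagent → target, rate k1*[substrate]*[reagent]^1.5 (k = 0.180 /M^1.5/s, Ea = 39.0 kJ/mol)
    substrate + target → side product (k = 6.00 × 10⁻⁴ /M/s, Ea = 70.0 kJ/mol)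
    (constants at 25 °C)

West minus south-west is 8.7 percentage points, and it would be −30 points if temperature did nothing to the turning of substrate + reagent into target, the largest single effect on that difference. South-west is held at 59.2 % in part by the using up of reagent and the length of the run, acting together. Without the side step west would hold 89.1 % instead of 67.9 %, which is part of its shortfall. That step needs substrate, however, and west, charged with a surplus share of 5.33 %, has 1.38 % substrate left at 8.00 h, with target at 67.9 % then and 67.8 % at 80.0 h. South-west charged with 38 mM of substrate has a surplus share of 62.6 %, and at 8.00 h it holds 65.8 % substrate beside 32.4 % target.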